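**Plan**

- Numbering: ring A is the 3,5-dibromo-2-methoxyphenoxy ring. In ring B, C1' carries the ether oxygen, C2' the OH, C3' and C5' the bromines and C6' the OMe.
- Enabling feature: C2', C1' and C6' are three neighbouring oxygen-bearing carbons with the aryloxy carbon C1' in the middle, so ring B is a 2-aryloxycyclohexane-1,3-dione raised to the aromatic oxidation level.
- Cuts, in retrosynthetic order: C3'–Br and C5'–Br; the aromatic unsaturation and the C6'O–CH3 bond (back to the symmetric dione); the ring bond C1'–C2' (Claisen); the C1'–O bond to ring A (phenol plus bromomethyl ketone).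
- Forward: ring A is bought intact and converted into its phenol, and the six-carbon keto ester chain is attached through that oxygen. Ring B is then closed, desymmetrised as its mono methyl enol ether, dehydrogenated to the phenol and brominated twice.
- Stereochemistry: the target has no stereocentre and the diaryl ether rotates freely, so nothing has to be controlled.

Key step: step 5

Remark: in keto ester 8 the chain is numbered from the ester carbonyl (C1) to the OCH2 carbon (C6). C6 becomes C1'; because dione 10 is symmetric, C1 and C5 are interchangeable as C2'/C6'. Compounds 1 and 5 are taken as catalogue chemicals.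

**Route**

Step 1
Reactants: 1 3,5-dibromosalicylaldehyde (3,5-dibromo-2-hydroxybenzaldehyde)
Product: 2 3,5-dibromo-2-methoxybenzaldehyde
Conditions: MeI, K2CO3, DMF, rt
Reagents that add atoms: iodomethane, CI
Why: Williamson ether synthesis, in which the phenol of 1 (acidified by the ortho-formyl group and two bromines) is deprotonated by carbonate and methylated by SN2 attack on iodomethane while the aldehyde and aryl bromides stay untouched.

Step 2
Reactants: 2 3,5-dibromo-2-methoxybenzaldehyde
Product: 4 3,5-dibromo-2-methoxyphenol, via aryl formate 3 (not isolated)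
Conditions: mCPBA, CH2Cl2, 40 °C; aq NaHCO3 wash; then K2CO3 (cat.), MeOH, rt
Reagents that add atoms: meta-chloroperoxybenzoic acid, O=C(OO)c1cccc(Cl)c1
Why: Baeyer–Villiger oxidation of an ortho-alkoxybenzaldehyde (the peracid variant of the Dakin reaction), in which the aryl group, supported by the ortho-methoxy oxygen, should migrate in preference to hydride to give formate 3, which base-catalysed methanolysis cleaves to the phenol without touching the methyl ether or the bromides.

Step 3
Reactants: 5 methyl 5-chloro-5-oxopentanoate
Product: 7 methyl 6-bromo-5-oxohexanoate, via diazoketone 6 (not isolated)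
Conditions: CH2N2 (2.5 equiv), Et2O, 0 °C; then 48% aq HBr, 0 °C
Reagents that add atoms: diazomethane, C=[N+]=[N-]; hydrogen bromide, Br
Why: C-acylation of diazomethane (first stage of the Arndt–Eistert sequence, the excess reagent trapping HCl as chloromethane) followed by protonation of diazoketone 6 and SN2 displacement of dinitrogen by bromide, the classical conversion of an acid chloride into a bromomethyl ketone, to which the methyl ester is inert.

Step 4
Reactants: 4 3,5-dibromo-2-methoxyphenol; 7 methyl 6-bromo-5-oxohexanoate
Product: 8 methyl 6-(3,5-dibromo-2-methoxyphenoxy)-5-oxohexanoate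
Conditions: K2CO3, acetone, rt to 40 °C
Reagents that add atoms: none
Why: Williamson ether synthesis with an SN2-activated α-bromo ketone, in which the acidic dibromophenol is deprotonated by carbonate and displaces bromide at the primary carbon, the weak base being unlikely to start aldol or Claisen chemistry of the keto ester.

Step 5
Reactants: 8 methyl 6-(3,5-dibromo-2-methoxyphenoxy)-5-oxohexanoate
Product: 10 2-(3,5-dibromo-2-methoxyphenoxy)cyclohexane-1,3-dione, via potassium dionate 9 (not isolated)
Conditions: KOtBu (2.2 equiv), THF, 0 °C to rt; then 1 M HCl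
Reagents that add atoms: none
Why: tert-Butoxide deprotonates the chain reversibly, most readily at C6, which is flanked by the ketone and the aryloxy oxygen; this enolate carbon adds to the ester carbonyl C1, methoxide leaves, and the new C6–C1 bond (C1'–C2' of ring B) closes the cyclohexane-1,3-dione. The closest known reaction is the intramolecular Claisen (Dieckmann-type) condensation of 5-oxoalkanoates to cyclohexane-1,3-diones. Ring B closes in the 6-(enolendo)-exo-trig mode, which Baldwin's rules for enolates allow. No stereocentre is formed, since C2 of the product is enolised and the molecule has a mirror plane through C2 and C5. The site selectivity needed among the enolisable carbons C2, C4 and C6 is secured by ring size, because the C2 and C4 enolates could only close four-membered rings, and by reversibility, because every step is an equilibrium until the product is removed as the stabilised potassium dionate 9. Acidification releases 10, which is expected to exist largely as its enol.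

Step 6
Reactants: 10 2-(3,5-dibromo-2-methoxyphenoxy)cyclohexane-1,3-dione
Product: 11 2-(3,5-dibromo-2-methoxyphenoxy)-3-methoxycyclohex-2-en-1-one
Conditions: HC(OMe)3, TsOH·H2O (cat.), MeOH, rt
Reagents that add atoms: trimethyl orthoformate, COC(OC)OC; methanol, CO
Why: Acid-catalysed enol etherification of a cyclic 1,3-dione (a vinylogous Fischer esterification driven by the orthoformate), in which the two carbonyls of symmetric 10 are equivalent, so a single vinylogous ester should form that fixes one oxygen as the future C6' methoxy and leaves the other as the future C2' hydroxyl.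

Step 7
Reactants: 11 2-(3,5-dibromo-2-methoxyphenoxy)-3-methoxycyclohex-2-en-1-one
Product: 16 2-(3,5-dibromo-2-methoxyphenoxy)-3-methoxyphenol, via lithium enolate 12 (not isolated), via α'-selenide 13 (not isolated), via selenoxide 14 (not isolated), via dienone 15 (not isolated)
Conditions: LiN(SiMe3)2, THF, −78 °C; PhSeCl, −78 °C; then AcOH, 30% H2O2, 0 °C to rt
Reagents that add atoms: none
Why: Ketone dehydrogenation by α-selenenylation and selenoxide syn-elimination, in which LiN(SiMe3)2 removes the kinetic α'-proton of the vinylogous ester (it is too weak a base to metalate the C–H between the bromines of ring A), enolate 12 is selenenylated to 13, peroxide oxidises selenium, selenoxide 14 eliminates below room temperature to cross-conjugated dienone 15, and this keto tautomer of the phenol aromatises spontaneously while excess peroxide carries the expelled PhSeOH on to PhSeO2H.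

Step 8
Reactants: 16 2-(3,5-dibromo-2-methoxyphenoxy)-3-methoxyphenol
Product: 17 4,6-dibromo-2-(3,5-dibromo-2-methoxyphenoxy)-3-methoxyphenol (target)
Conditions: NBS (2.05 equiv), MeCN, 0 °C to rt
Reagents that add atoms: N-bromosuccinimide, O=C1CCC(=O)N1Br
Why: Electrophilic aromatic bromination of the activated ring, in which C3' and C5' are each ortho to one and para to the other of the OH and OMe groups, the remaining C4' is meta to both, and ring A (two bromines, every position ortho or para to its methoxy group already occupied) should not compete at two equivalents of NBS.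

**Compound list**

1 | 3,5-dibromosalicylaldehyde (3,5-dibromo-2-hydroxybenzaldehyde) | O=Cc1cc(Br)cc(Br)c1O | starting material
2 | 3,5-dibromo-2-methoxybenzaldehyde | COc1c(Br)cc(Br)cc1C=O | intermediate
3 | 3,5-dibromo-2-methoxyphenyl formate | COc1c(Br)cc(Br)cc1OC=O | intermediate
4 | 3,5-dibromo-2-methoxyphenol | COc1c(Br)cc(Br)cc1O | intermediate
5 | methyl 5-chloro-5-oxopentanoate | COC(=O)CCCC(Cl)=O | starting material
6 | methyl 6-diazo-5-oxohexanoate | COC(=O)CCCC(=O)C=[N+]=[N-] | intermediate
7 | methyl 6-bromo-5-oxohexanoate | COC(=O)CCCC(=O)CBr | intermediate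
8 | methyl 6-(3,5-dibromo-2-methoxyphenoxy)-5-oxohexanoate | COC(=O)CCCC(=O)COc1cc(Br)cc(Br)c1OC | intermediate
9 | potassium 2-(3,5-dibromo-2-methoxyphenoxy)-3-oxocyclohex-1-en-1-olate | [K+].[O-]C1=C(Oc2cc(Br)cc(Br)c2OC)C(=O)CCC1 | intermediate
10 | 2-(3,5-dibromo-2-methoxyphenoxy)cyclohexane-1,3-dione | COc1c(Br)cc(Br)cc1OC1C(=O)CCCC1=O | intermediate
11 | 2-(3,5-dibromo-2-methoxyphenoxy)-3-methoxycyclohex-2-en-1-one | COC1=C(Oc2cc(Br)cc(Br)c2OC)C(=O)CCC1 | intermediate
12 | lithium 6-(3,5-dibromo-2-methoxyphenoxy)-5-methoxycyclohexa-1,5-dien-1-olate | [Li+].[O-]C1=CCCC(OC)=C1Oc1cc(Br)cc(Br)c1OC | intermediate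
13 | 2-(3,5-dibromo-2-methoxyphenoxy)-3-methoxy-6-(phenylselanyl)cyclohex-2-en-1-one (racemic) | COC1=C(Oc2cc(Br)cc(Br)c2OC)C(=O)C([Se]c2ccccc2)CC1 | intermediate
14 | 2-(3,5-dibromo-2-methoxyphenoxy)-3-methoxy-6-(phenylseleninyl)cyclohex-2-en-1-one (mixture of stereoisomers at C6 and Se) | COC1=C(Oc2cc(Br)cc(Br)c2OC)C(=O)C([Se](=O)c2ccccc2)CC1 | intermediate
15 | 2-(3,5-dibromo-2-methoxyphenoxy)-3-methoxycyclohexa-2,5-dien-1-one | COC1=C(Oc2cc(Br)cc(Br)c2OC)C(=O)C=CC1 | intermediate
16 | 2-(3,5-dibromo-2-methoxyphenoxy)-3-methoxyphenol | COc1cccc(O)c1Oc1cc(Br)cc(Br)c1OC | intermediate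
17 | 4,6-dibromo-2-(3,5-dibromo-2-methoxyphenoxy)-3-methoxyphenol | COc1c(Br)cc(Br)cc1Oc1c(O)c(Br)cc(Br)c1OC | target

**Step count**

Total: 8 steps. Longest linear sequence: 7 steps (1 → 2 → 4 → 8 → 10 → 11 → 16 → 17); the bromoketone branch (step 3) joins at step 4.

**Steps most likely to fail, and fallbacks**

Step 7. Proton exchange between enolate 12 and the more acidic selenide 13 may lead to double selenenylation. The electron-rich phenol may also be attacked, as it forms, by electrophilic selenium species or by peroxide, giving selenenylated or quinoid material. The fallback sets out from 11 and returns at 16, and keeps selenium and peroxide away from the free phenol. The enolate generated with LiN(SiMe3)2 in THF at −78 °C would be trapped with TBSOTf to give tert-butyl{[6-(3,5-dibromo-2-methoxyphenoxy)-5-methoxycyclohexa-1,5-dien-1-yl]oxy}dimethylsilane F1. This silyloxy cyclohexa-1,3-diene should be dehydrogenated by DDQ with 2,6-lutidine in benzene at rt (hydride abstraction, then proton loss) to the aryl silyl ether tert-butyl[2-(3,5-dibromo-2-methoxyphenoxy)-3-methoxyphenoxy]dimethylsilane F2. A regioisomeric dienol ether formed by γ-deprotonation would converge on the same arene. Bu4NF in THF would then free phenol 16.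

Step 5. Bimolecular aldol or Claisen condensation between two chains may outrun ring closure, because the reacting enolate carbon is oxygen-substituted and hindered, and prolonged exposure to alkoxide may degrade the α-aryloxy ketone. The fallback sets out from 4 and returns at 10; it takes ring B from a preformed six-membered ring and forms the C1'–O bond instead. Commercial cyclohexane-1,3-dione would undergo diazo transfer (4-acetamidobenzenesulfonyl azide, Et3N, MeCN, rt) to 2-diazocyclohexane-1,3-dione F3. Its rhodium carbenoid, generated with Rh2(OAc)4 (cat.) in benzene at 80 °C, should insert into the O–H bond of phenol 4 to give dione 10 directly. Compounds 5, 7 and 8 would then not be needed.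

Step 2. Hydride instead of aryl migration in the peracid adduct may divert the aldehyde to the benzoic acid. Ring A is electron-poor and its methoxy group is twisted out of conjugation by two ortho neighbours. The fallback sets out from 2 and returns at 4, replacing the oxygen-insertion by a degradation through nitrogen. Pinnick oxidation (NaClO2, NaH2PO4, 2-methyl-2-butene, t-BuOH/H2O) would give 3,5-dibromo-2-methoxybenzoic acid F4. Diphenylphosphoryl azide and Et3N in toluene at 80 °C would convert it through 3,5-dibromo-2-methoxybenzoyl azide F5 into 1,5-dibromo-3-isocyanato-2-methoxybenzene F6 (Curtius rearrangement). Aqueous HCl would hydrolyse the isocyanate to 3,5-dibromo-2-methoxyaniline F7. Diazotisation (NaNO2, aq H2SO4, 0 °C) would give 3,5-dibromo-2-methoxybenzenediazonium hydrogensulfate F8, which on heating in dilute H2SO4 should hydrolyse to phenol 4.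

**Further compounds**

F1 | step 7 | tert-butyl{[6-(3,5-dibromo-2-methoxyphenoxy)-5-methoxycyclohexa-1,5-dien-1-yl]oxy}dimethylsilane | COC1=C(Oc2cc(Br)cc(Br)c2OC)C(O[Si](C)(C)C(C)(C)C)=CCC1
F2 | step 7 | tert-butyl[2-(3,5-dibromo-2-methoxyphenoxy)-3-methoxyphenoxy]dimethylsilane | COc1cccc(O[Si](C)(C)C(C)(C)C)c1Oc1cc(Br)cc(Br)c1OC
F3 | step 5 | 2-diazocyclohexane-1,3-dione | O=C1CCCC(=O)C1=[N+]=[N-]
F4 | step 2 | 3,5-dibromo-2-methoxybenzoic acid | COc1c(Br)cc(Br)cc1C(O)=O
F5 | step 2 | 3,5-dibromo-2-methoxybenzoyl azide | COc1c(Br)cc(Br)cc1C(=O)N=[N+]=[N-]
F6 | step 2 | 1,5-dibromo-3-isocyanato-2-methoxybenzene | COc1c(Br)cc(Br)cc1N=C=O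
F7 | step 2 | 3,5-dibromo-2-methoxyaniline | COc1c(Br)cc(Br)cc1N
F8 | step 2 | 3,5-dibromo-2-methoxybenzenediazonium hydrogensulfate | COc1c(Br)cc(Br)cc1[N+]#N.OS([O-])(=O)=O
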